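**Strategy**

Everything rests on removing C2 of dihydrofuran ring A (O1, C2, C3, C3a, C7a) as a one-carbon benzylidene unit. In the central benzene ring B, C3a lies between the oxygenated carbons C4 and C7a, so O1, C7a, C3a and the benzylic C3 can be unmasked as an o-quinone methide from a racemic sulfone. A chiral sulfonium ylide carrying the 4-oxygenated aryl group adds its carbon to C3 and the phenoxide then closes ring A at O1–C2, setting both stereocentres in one operation. The same annulation builds the second dihydrobenzofuran; a Heck reaction, an acid-mediated Friedel–Crafts closure of the seven-membered ring and hydrogenolysis finish the synthesis.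

Key step: step 6

Locants: ring A/ring B are the first 2,3-dihydro-1-benzofuran (O1, C2, C3, C3a, C4–C7, C7a). Ring C (benzene) and ring D (dihydrofuran) are the second one, with primed locants. Ring E is the cycloheptane.

Assumption: the sulfide with the descriptors (1R,4R,5R) is taken to induce the (2S,3S) sense, by analogy with its benzylidene transfer to aldehydes; should the opposite sense be found, its enantiomer (from the other limonene enantiomer) replaces it in steps 5, 6 and 11.

Assumption: the new centre of ring E is taken to form under substrate control by C3', as in related acid-mediated closures of viniferin-type stilbenes.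

**Route**

Step 1
Reactants: 1 4-bromo-2,6-dimethoxybenzaldehyde
Product: 2 4-bromo-2,6-dihydroxybenzaldehyde
Conditions: BBr3, CH2Cl2, −78 °C to rt; H2O
Reagents that add atoms: none
Why: Lewis-acid ether cleavage, in which BBr3 removes both methyl groups (each assisted by chelation to the ortho formyl group) and leaves the aryl bromide untouched.

Step 2
Reactants: 2 4-bromo-2,6-dihydroxybenzaldehyde
Product: 3 2-(benzyloxy)-4-bromo-6-hydroxybenzaldehyde
Conditions: BnBr (1.0 equiv), K2CO3, DMF, 0 °C to rt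
Reagents that add atoms: benzyl bromide BrCc1ccccc1
Why: Williamson etherification that should stop after one benzylation, because the remaining hydroxyl is locked in a hydrogen bond to the formyl oxygen and is much less reactive.

Step 3
Reactants: 3 2-(benzyloxy)-4-bromo-6-hydroxybenzaldehyde; 4 1,3-bis(benzyloxy)-5-bromobenzene
Product: 6 racemic o-hydroxybenzhydrol of ring B, via aryl Grignard reagent 5 (not isolated)
Conditions: 4, Mg, THF, reflux; then 3 (0.45 equiv), THF, 0 °C; aq. NH4Cl
Reagents that add atoms: none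
Why: Grignard addition in which the first equivalent deprotonates the phenol and the second adds to the aldehyde, the aryl bromide of 3 being inert to an arylmagnesium halide at 0 °C; the carbinol centre is racemic and is erased in step 6.

Step 4
Reactants: 6 racemic o-hydroxybenzhydrol of ring B
Product: 7 racemic o-hydroxybenzhydryl sulfone
Conditions: 4-MeC6H4SO2H, CH2Cl2, rt
Reagents that add atoms: 4-methylbenzenesulfinic acid Cc1ccc(cc1)S(=O)O
Why: SN1-type substitution through the doubly ortho-oxygenated benzhydryl cation (protonated o-quinone methide), which is captured at sulfur to give the storable quinone methide precursor.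

Step 5
Reactants: 8 (1R,4R,5R)-isothiocineole; 9 1-(benzyloxy)-4-(bromomethyl)benzene
Product: 10 isothiocineole-derived 4-(benzyloxy)benzylsulfonium tetrafluoroborate
Conditions: NaBF4, CH2Cl2/H2O, rt
Reagents that add atoms: sodium tetrafluoroborate [Na+].F[B-](F)(F)F
Why: SN2 S-alkylation on the less hindered (exo) lone pair of the rigid bicyclic sulfide should give a single sulfonium diastereomer, and exchange to the non-nucleophilic tetrafluoroborate prevents dealkylation.

Step 6
Reactants: 7 racemic o-hydroxybenzhydryl sulfone; 10 isothiocineole-derived 4-(benzyloxy)benzylsulfonium tetrafluoroborate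
Product: 14 (2S,3S)-4-(benzyloxy)-2-[4-(benzyloxy)phenyl]-3-[3,5-bis(benzyloxy)phenyl]-6-bromo-2,3-dihydro-1-benzofuran, via o-quinone methide 11 (not isolated), via sulfonium ylide 12 (not isolated), via phenoxide–sulfonium betaine 13 (not isolated)
Conditions: Cs2CO3 (3 equiv), MeCN/CH2Cl2, −20 °C to rt
Reagents that add atoms: none
Why: Cs2CO3 converts sulfone 7 into o-quinone methide 11 (loss of sulfinate) and salt 10 into ylide 12; conjugate addition of the ylidic carbon to the methide carbon forms C2–C3 and gives betaine 13, whose phenoxide oxygen then displaces the sulfide at C2 to form O1–C2. The reaction type is the formal [4+1] annulation of o-quinone methides with sulfonium ylides to trans-2,3-dihydrobenzofurans, run here with an isothiocineole-derived benzylide of the kind used for asymmetric benzylidene transfer to aldehydes and imines. Ring A closes in a 5-exo-tet mode. Both centres arise in the C–C bond formation: the sulfonium auxiliary exposes one face of the ylidic carbon and so fixes C2 (R in 13, S after backside displacement), while the anti approach of the achiral quinone methide places C3 (S) trans to it. The step needs addition of the ylide to the methide carbon in preference to Stevens or Sommelet–Hauser rearrangement, high ylide-face selectivity and anti selectivity; the first is secured by generating the strongly electrophilic quinone methide slowly beside the ylide, the others rest on the rigid bicyclic sulfonium group and are the least certain element of the route. A cis by-product would be removed by chromatography and not epimerised, since inversion at C2 alone could lead into the enantiomeric trans series.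

Step 7
Reactants: 15 5-bromobenzene-1,3-diol
Product: 16 2-bromo-4,6-dihydroxybenzaldehyde
Conditions: POCl3, DMF, MeCN, 0 °C to rt; then H2O, 50 °C
Reagents that add atoms: N,N-dimethylformamide CN(C)C=O; water O
Why: Vilsmeier–Haack formylation should go para to one hydroxyl and ortho to the other, as with other 5-substituted resorcinols, the position between the two hydroxyls being less reactive towards the chloroiminium ion.

Step 8
Reactants: 16 2-bromo-4,6-dihydroxybenzaldehyde
Product: 17 4-(benzyloxy)-2-bromo-6-hydroxybenzaldehyde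
Conditions: BnBr (1.0 equiv), NaHCO3, MeCN, 60 °C
Reagents that add atoms: benzyl bromide BrCc1ccccc1
Why: Williamson etherification selective for the 4-hydroxyl, which is the more acidic one and is not hydrogen-bonded to the formyl group.

Step 9
Reactants: 14 dihydrobenzofuran bromide (ring A/B unit); 17 4-(benzyloxy)-2-bromo-6-hydroxybenzaldehyde
Product: 20 o-hydroxybenzhydrol joining ring B to ring C (carbinol epimers), via aryllithium 18 (not isolated), via sodium phenolate 19 (not isolated)
Conditions: 17, NaH, THF, 0 °C; 14, n-BuLi, THF, −78 °C; combine, −78 °C to 0 °C; aq. NH4Cl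
Reagents that add atoms: none
Why: bromine–lithium exchange followed by 1,2-addition of the aryllithium to the aldehyde, whose phenol is masked as its sodium salt so that no aryllithium is consumed; addition to the formyl group is far faster than exchange with the bromide of ring C, and the carbinol centre is erased in step 11.

Step 10
Reactants: 20 o-hydroxybenzhydrol joining ring B to ring C
Product: 21 o-hydroxybenzhydryl sulfone of ring C (epimers)
Conditions: 4-MeC6H4SO2H, CH2Cl2, 0 °C to rt
Reagents that add atoms: 4-methylbenzenesulfinic acid Cc1ccc(cc1)S(=O)O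
Why: the same SN1-type sulfination as in step 4, the cation being stabilised by the ortho hydroxyl and para benzyloxy groups of ring C, under acidity too weak to open ring A irreversibly.

Step 11
Reactants: 21 o-hydroxybenzhydryl sulfone of ring C; 10 isothiocineole-derived 4-(benzyloxy)benzylsulfonium tetrafluoroborate
Product: 24 bis(dihydrobenzofuran) bromide with rings A to D in place, via o-quinone methide 22 (not isolated), via phenoxide–sulfonium betaine 23 (not isolated)
Conditions: Cs2CO3 (3 equiv), MeCN/CH2Cl2, −20 °C to rt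
Reagents that add atoms: none
Why: the same formal [4+1] annulation of an o-quinone methide with a sulfonium ylide closes ring D (5-exo-tet): Cs2CO3 releases 22 from sulfone 21 and deprotonates salt 10 as in step 6 to the ylide already listed as 12, the auxiliary fixes C2' (S after inversion) under reagent control because the ring A stereocentres are remote, and the anti approach places C3' (S) trans to it.

Step 12
Reactants: 25 2,4-bis(benzyloxy)benzaldehyde
Product: 26 2,4-bis(benzyloxy)-1-ethenylbenzene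
Conditions: Ph3PCH3Br, KOtBu, THF, 0 °C to rt
Reagents that add atoms: methyltriphenylphosphonium bromide C[P+](c1ccccc1)(c1ccccc1)c1ccccc1.[Br-]
Why: Wittig methylenation of an aromatic aldehyde with the non-stabilised ylide.

Step 13
Reactants: 24 bis(dihydrobenzofuran) bromide; 26 2,4-bis(benzyloxy)-1-ethenylbenzene
Product: 27 (E)-stilbene (open trimer octabenzyl ether)
Conditions: Pd(OAc)2, P(o-tol)3, Et3N, DMF, 100 °C
Reagents that add atoms: none
Why: Mizoroki–Heck reaction in which oxidative addition of the aryl bromide to zerovalent palladium formed in situ, insertion at the terminal carbon of the styrene and syn β-hydride elimination should give the (E)-alkene; the alkene geometry is not critical for step 14.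

Step 14
Reactants: 27 (E)-stilbene (open trimer octabenzyl ether)
Product: 28 octa-O-benzyl ether of the target
Conditions: TsOH·H2O (cat.), (CF3)2CHOH/CH2Cl2, 0 °C to rt
Reagents that add atoms: none
Why: intramolecular Friedel–Crafts alkylation in which protonation at the alkene carbon next to ring C gives the 2,4-bis(benzyloxy)benzyl cation, which is attacked by C7 of ring B (para to the C4 benzyloxy group and ortho to the tied-back O1, whereas C5 is flanked by the benzyloxy group) to close ring E, the new centre being set by C3' with the aryl group cis to H-3'.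

Step 15
Reactants: 28 octa-O-benzyl ether of the target
Product: 29 target CNP0154774.1
Conditions: H2 (1 atm), Pd/C, EtOAc/MeOH, rt
Reagents that add atoms: none
Why: hydrogenolysis of the eight aryl benzyl ethers over palladium, which should be much faster than cleavage of the cyclic benzylic C–O bonds of rings A and D and touches no stereocentre.

**Compound list**

1 | 4-bromo-2,6-dimethoxybenzaldehyde | COc1cc(Br)cc(OC)c1C=O | starting material
2 | 4-bromo-2,6-dihydroxybenzaldehyde | Oc1cc(Br)cc(O)c1C=O | intermediate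
3 | 2-(benzyloxy)-4-bromo-6-hydroxybenzaldehyde | Oc1cc(Br)cc(OCc2ccccc2)c1C=O | intermediate
4 | 1,3-bis(benzyloxy)-5-bromobenzene | Brc1cc(OCc2ccccc2)cc(OCc2ccccc2)c1 | starting material
5 | [3,5-bis(benzyloxy)phenyl]magnesium bromide (not isolated) | Br[Mg]c1cc(OCc2ccccc2)cc(OCc2ccccc2)c1 | intermediate
6 | rac-3-(benzyloxy)-2-{[3,5-bis(benzyloxy)phenyl](hydroxy)methyl}-5-bromophenol | Oc1cc(Br)cc(OCc2ccccc2)c1C(O)c1cc(OCc2ccccc2)cc(OCc2ccccc2)c1 | intermediate
7 | rac-3-(benzyloxy)-2-{[3,5-bis(benzyloxy)phenyl](4-methylbenzenesulfonyl)methyl}-5-bromophenol | Oc1cc(Br)cc(OCc2ccccc2)c1C(c1cc(OCc2ccccc2)cc(OCc2ccccc2)c1)S(=O)(=O)c1ccc(C)cc1 | intermediate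
8 | (1R,4R,5R)-4,7,7-trimethyl-6-thiabicyclo[3.2.1]octane (isothiocineole) | C[C@@H]1CC[C@@H]2C[C@H]1SC2(C)C | starting material
9 | 1-(benzyloxy)-4-(bromomethyl)benzene | BrCc1ccc(OCc2ccccc2)cc1 | starting material
10 | (1R,4R,5R,6R)-6-[4-(benzyloxy)benzyl]-4,7,7-trimethyl-6-thiabicyclo[3.2.1]octan-6-ium tetrafluoroborate | C[C@@H]1CC[C@@H]2C[C@H]1[S@@+](Cc1ccc(OCc3ccccc3)cc1)C2(C)C.F[B-](F)(F)F | intermediate
11 | 5-(benzyloxy)-6-[3,5-bis(benzyloxy)benzylidene]-3-bromocyclohexa-2,4-dien-1-one, alkene geometry not defined (not isolated) | O=C1C=C(Br)C=C(OCc2ccccc2)C1=Cc1cc(OCc2ccccc2)cc(OCc2ccccc2)c1 | intermediate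
12 | sulfonium ylide of 10, deprotonated at the benzylic carbon, bicycle and sulfur as in 10 (not isolated) | C[C@@H]1CC[C@@H]2C[C@H]1[S@@+]([CH-]c1ccc(OCc3ccccc3)cc1)C2(C)C | intermediate
13 | betaine: phenolate of ring B carrying at C3 (S) the 3,5-bis(benzyloxy)phenyl group and at C2 (R) the 4-(benzyloxy)phenyl group and the bicyclic sulfonium group of 10 (not isolated) | C[C@@H]1CC[C@@H]2C[C@H]1[S@@+]([C@@H](c1ccc(OCc3ccccc3)cc1)[C@@H](c1cc(OCc3ccccc3)cc(OCc3ccccc3)c1)c1c([O-])cc(Br)cc1OCc1ccccc1)C2(C)C | intermediate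
14 | (2S,3S)-4-(benzyloxy)-2-[4-(benzyloxy)phenyl]-3-[3,5-bis(benzyloxy)phenyl]-6-bromo-2,3-dihydro-1-benzofuran | c5ccccc5COc1ccc([C@H]2Oc3cc(Br)cc(OCc5ccccc5)c3[C@@H]2c2cc(OCc5ccccc5)cc(OCc5ccccc5)c2)cc1 | intermediate
15 | 5-bromobenzene-1,3-diol | Oc1cc(O)cc(Br)c1 | starting material
16 | 2-bromo-4,6-dihydroxybenzaldehyde | Oc1cc(O)cc(Br)c1C=O | intermediate
17 | 4-(benzyloxy)-2-bromo-6-hydroxybenzaldehyde | Oc1cc(OCc2ccccc2)cc(Br)c1C=O | intermediate
18 | {(2S,3S)-4-(benzyloxy)-2-[4-(benzyloxy)phenyl]-3-[3,5-bis(benzyloxy)phenyl]-2,3-dihydro-1-benzofuran-6-yl}lithium (not isolated) | c5ccccc5COc1ccc([C@H]2Oc3cc([Li])cc(OCc5ccccc5)c3[C@@H]2c2cc(OCc5ccccc5)cc(OCc5ccccc5)c2)cc1 | intermediate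
19 | sodium 5-(benzyloxy)-3-bromo-2-formylphenolate (not isolated) | [Na+].[O-]c1cc(OCc2ccccc2)cc(Br)c1C=O | intermediate
20 | [(2S,3S)-4-(benzyloxy)-2-[4-(benzyloxy)phenyl]-3-[3,5-bis(benzyloxy)phenyl]-2,3-dihydro-1-benzofuran-6-yl][4-(benzyloxy)-2-bromo-6-hydroxyphenyl]methanol, carbinol epimers | c5ccccc5COc1ccc([C@H]2Oc3cc(cc(OCc5ccccc5)c3[C@@H]2c2cc(OCc5ccccc5)cc(OCc5ccccc5)c2)C(O)c2c(O)cc(OCc5ccccc5)cc2Br)cc1 | intermediate
21 | 5-(benzyloxy)-3-bromo-2-{[(2S,3S)-4-(benzyloxy)-2-[4-(benzyloxy)phenyl]-3-[3,5-bis(benzyloxy)phenyl]-2,3-dihydro-1-benzofuran-6-yl](4-methylbenzenesulfonyl)methyl}phenol, epimers | c5ccccc5COc1ccc([C@H]2Oc3cc(cc(OCc5ccccc5)c3[C@@H]2c2cc(OCc5ccccc5)cc(OCc5ccccc5)c2)C(c2c(O)cc(OCc5ccccc5)cc2Br)S(=O)(=O)c2ccc(C)cc2)cc1 | intermediate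
22 | 3-(benzyloxy)-5-bromo-6-{[(2S,3S)-4-(benzyloxy)-2-[4-(benzyloxy)phenyl]-3-[3,5-bis(benzyloxy)phenyl]-2,3-dihydro-1-benzofuran-6-yl]methylidene}cyclohexa-2,4-dien-1-one, alkene geometry not defined (not isolated) | c5ccccc5COc1ccc([C@H]2Oc3cc(cc(OCc5ccccc5)c3[C@@H]2c2cc(OCc5ccccc5)cc(OCc5ccccc5)c2)C=C2C(=O)C=C(OCc5ccccc5)C=C2Br)cc1 | intermediate
23 | betaine: phenolate of ring C (5-benzyloxy, 3-bromo) whose benzylic carbon C3' carries the ring A/B unit of 14 and is bonded to C2', which carries the 4-(benzyloxy)phenyl group and the bicyclic sulfonium group of 10 (not isolated) | C[C@@H]1CC[C@@H]2C[C@H]1[S@@+]([C@@H](c1ccc(OCc3ccccc3)cc1)[C@@H](c1cc3O[C@H](c4ccc(OCc5ccccc5)cc4)[C@@H](c4cc(OCc5ccccc5)cc(OCc5ccccc5)c4)c3c(OCc3ccccc3)c1)c1c([O-])cc(OCc3ccccc3)cc1Br)C2(C)C | intermediate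
24 | (2S,3S)-4-(benzyloxy)-6-{(2S,3S)-6-(benzyloxy)-2-[4-(benzyloxy)phenyl]-4-bromo-2,3-dihydro-1-benzofuran-3-yl}-2-[4-(benzyloxy)phenyl]-3-[3,5-bis(benzyloxy)phenyl]-2,3-dihydro-1-benzofuran | c5ccccc5COc1ccc([C@H]2Oc3cc(cc(OCc5ccccc5)c3[C@@H]2c2cc(OCc5ccccc5)cc(OCc5ccccc5)c2)[C@H]2c3c(cc(OCc5ccccc5)cc3O[C@@H]2c2ccc(OCc5ccccc5)cc2)Br)cc1 | intermediate
25 | 2,4-bis(benzyloxy)benzaldehyde | O=Cc1ccc(OCc2ccccc2)cc1OCc1ccccc1 | starting material
26 | 2,4-bis(benzyloxy)-1-ethenylbenzene | C=Cc1ccc(OCc2ccccc2)cc1OCc1ccccc1 | intermediate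
27 | (2S,3S)-4-(benzyloxy)-6-{(2S,3S)-6-(benzyloxy)-2-[4-(benzyloxy)phenyl]-4-[(E)-2-[2,4-bis(benzyloxy)phenyl]ethenyl]-2,3-dihydro-1-benzofuran-3-yl}-2-[4-(benzyloxy)phenyl]-3-[3,5-bis(benzyloxy)phenyl]-2,3-dihydro-1-benzofuran | c5ccccc5COc1ccc([C@H]2Oc3cc(cc(OCc5ccccc5)c3[C@@H]2c2cc(OCc5ccccc5)cc(OCc5ccccc5)c2)[C@H]2c3c(cc(OCc5ccccc5)cc3O[C@@H]2c2ccc(OCc5ccccc5)cc2)/C=C/c2ccc(OCc5ccccc5)cc2OCc5ccccc5)cc1 | intermediate
28 | octa-O-benzyl ether of 29 (all eight phenols benzylated, five stereocentres as in 29) | c5ccccc5COc1ccc([C@H]2Oc3c4c(cc(OCc5ccccc5)c3[C@@H]2c2cc(OCc5ccccc5)cc(OCc5ccccc5)c2)[C@H]2c3c(cc(OCc5ccccc5)cc3O[C@@H]2c2ccc(OCc5ccccc5)cc2)C[C@H]4c2ccc(OCc5ccccc5)cc2OCc5ccccc5)cc1 | intermediate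
29 | CNP0154774.1: octaphenol with trans ring A (C2 S, C3 S; 4-hydroxyphenyl and 3,5-dihydroxyphenyl), trans ring D (C2' S, C3' S; 4-hydroxyphenyl) and ring E joining C7 of ring B to ring C through CH(2,4-dihydroxyphenyl)–CH2 (S) | Oc1ccc([C@H]2Oc3c4c(cc(O)c3[C@@H]2c2cc(O)cc(O)c2)[C@H]2c3c(cc(O)cc3O[C@@H]2c2ccc(O)cc2)C[C@H]4c2ccc(O)cc2O)cc1 | target

**Step count**

Total: 15 steps. Longest linear sequence: 11 steps (1, 2, 3, 4, 6, 9, 10, 11, 13, 14, 15).

**Steps most likely to fail**

Step 6. The risk is low ylide-face or anti/syn discrimination when the ylide adds to the quinone methide (erosion of enantiomeric or diastereomeric purity), or rearrangement of the ylide before it adds. The fallback sets out from 3 and returns at 14; it fixes C3 by catalyst control and closes ring A through the benzylic cation. Henry condensation of 3 with nitromethane (NH4OAc, AcOH, heat) would give (E)-3-(benzyloxy)-5-bromo-2-(2-nitroethenyl)phenol F1. Hayashi–Miyaura addition of [3,5-bis(benzyloxy)phenyl]boronic acid ([RhCl(C2H4)2]2, chiral bicyclic diene ligand, KOH, dioxane/H2O) would give the (S)-nitroalkane F2. A buffered Nef reaction (NaOMe; then TiCl3, NH4OAc) would give the lactol F3, in which the epimerisable aldehyde is masked. [4-(Benzyloxy)phenyl]magnesium bromide would open it to the diol F4. TsOH in CH2Cl2 would then form O1–C2 by capture of the 4-benzyloxybenzyl cation, trans to C3, giving 14.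

Step 11. The risk is slow addition to the hindered, ortho-bromo-substituted quinone methide (so that it dimerises or is hydrolysed), or poor selectivity at C2' and C3'. The fallback sets out from 17 and 14 and returns at 24. Henry condensation of 17 would give (E)-5-(benzyloxy)-3-bromo-2-(2-nitroethenyl)phenol F5. Miyaura borylation of 14 (bis(pinacolato)diboron, PdCl2(dppf), KOAc, dioxane) would give the pinacol boronate F6. Hayashi–Miyaura addition of F6 to F5 ([RhCl(C2H4)2]2, chiral diene ligand, KOH) would set C3' in the nitroalkane F7. The Nef reaction would give the lactol F8, [4-(benzyloxy)phenyl]magnesium bromide the diol F9, and TsOH-mediated cyclodehydration would close ring D trans to give 24.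

Step 14. The risk is attack of the cation at C5 of ring B in place of C7, or acid-induced opening and rearrangement of rings A and D. The fallback sets out from 27 and returns at 29; it reverses the order of events so that a free hydroxyl directs the closure. Non-reductive debenzylation (BCl3, pentamethylbenzene, CH2Cl2, −78 °C) would keep the alkene and give the free octaphenol stilbene F10. Dilute HCl in MeOH would then cyclise it, with the free C4 hydroxyl of ring B activating the para position C7, to give 29 directly.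

**Further compounds**

F1 | step 6 | (E)-3-(benzyloxy)-5-bromo-2-(2-nitroethenyl)phenol | Oc1cc(Br)cc(OCc2ccccc2)c1/C=C/[N+](=O)[O-]
F2 | step 6 | 3-(benzyloxy)-2-{(1S)-1-[3,5-bis(benzyloxy)phenyl]-2-nitroethyl}-5-bromophenol | Oc1cc(Br)cc(OCc2ccccc2)c1[C@@H](C[N+](=O)[O-])c1cc(OCc2ccccc2)cc(OCc2ccccc2)c1
F3 | step 6 | (3S)-4-(benzyloxy)-3-[3,5-bis(benzyloxy)phenyl]-6-bromo-2,3-dihydro-1-benzofuran-2-ol, anomers | OC1Oc2cc(Br)cc(OCc3ccccc3)c2[C@@H]1c1cc(OCc2ccccc2)cc(OCc2ccccc2)c1
F4 | step 6 | 3-(benzyloxy)-2-{(1S)-1-[3,5-bis(benzyloxy)phenyl]-2-[4-(benzyloxy)phenyl]-2-hydroxyethyl}-5-bromophenol, carbinol epimers | Oc1cc(Br)cc(OCc2ccccc2)c1[C@@H](C(O)c1ccc(OCc2ccccc2)cc1)c1cc(OCc2ccccc2)cc(OCc2ccccc2)c1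
F5 | step 11 | (E)-5-(benzyloxy)-3-bromo-2-(2-nitroethenyl)phenol | Oc1cc(OCc2ccccc2)cc(Br)c1/C=C/[N+](=O)[O-]
F6 | step 11 | 2-{(2S,3S)-4-(benzyloxy)-2-[4-(benzyloxy)phenyl]-3-[3,5-bis(benzyloxy)phenyl]-2,3-dihydro-1-benzofuran-6-yl}-4,4,5,5-tetramethyl-1,3,2-dioxaborolane | c5ccccc5COc1ccc([C@H]2Oc3cc(B4OC(C)(C)C(C)(C)O4)cc(OCc5ccccc5)c3[C@@H]2c2cc(OCc5ccccc5)cc(OCc5ccccc5)c2)cc1
F7 | step 11 | 5-(benzyloxy)-3-bromo-2-[(1S)-1-{(2S,3S)-4-(benzyloxy)-2-[4-(benzyloxy)phenyl]-3-[3,5-bis(benzyloxy)phenyl]-2,3-dihydro-1-benzofuran-6-yl}-2-nitroethyl]phenol | c5ccccc5COc1ccc([C@H]2Oc3cc(cc(OCc5ccccc5)c3[C@@H]2c2cc(OCc5ccccc5)cc(OCc5ccccc5)c2)[C@H](C[N+](=O)[O-])c2c(O)cc(OCc5ccccc5)cc2Br)cc1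
F8 | step 11 | (3S)-6-(benzyloxy)-4-bromo-3-{(2S,3S)-4-(benzyloxy)-2-[4-(benzyloxy)phenyl]-3-[3,5-bis(benzyloxy)phenyl]-2,3-dihydro-1-benzofuran-6-yl}-2,3-dihydro-1-benzofuran-2-ol, anomers | c5ccccc5COc1ccc([C@H]2Oc3cc(cc(OCc5ccccc5)c3[C@@H]2c2cc(OCc5ccccc5)cc(OCc5ccccc5)c2)[C@H]2c3c(cc(OCc5ccccc5)cc3OC2O)Br)cc1
F9 | step 11 | 5-(benzyloxy)-3-bromo-2-[(1S)-1-{(2S,3S)-4-(benzyloxy)-2-[4-(benzyloxy)phenyl]-3-[3,5-bis(benzyloxy)phenyl]-2,3-dihydro-1-benzofuran-6-yl}-2-[4-(benzyloxy)phenyl]-2-hydroxyethyl]phenol, carbinol epimers | c5ccccc5COc1ccc([C@H]2Oc3cc(cc(OCc5ccccc5)c3[C@@H]2c2cc(OCc5ccccc5)cc(OCc5ccccc5)c2)[C@H](C(O)c2ccc(OCc5ccccc5)cc2)c2c(O)cc(OCc5ccccc5)cc2Br)cc1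
F10 | step 14 | free octaphenol of 27: (E)-stilbene with rings A to D as in 29 and ring E not yet closed | Oc1ccc([C@H]2Oc3cc(cc(O)c3[C@@H]2c2cc(O)cc(O)c2)[C@H]2c3c(cc(O)cc3O[C@@H]2c2ccc(O)cc2)/C=C/c2ccc(O)cc2O)cc1
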